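**Plan** (plakortolide numbering: lactone C1(=O)–C2H2–C3H(OO)–C4(Me)(O)–C5H2–C6(Me)(OO)–(CH2)9–aryl)

1. Retrosynthesis: cut O–C3 (hydroperoxide oxa-Michael onto a butenolide) and C6–OO/C6–C7 (perhydrolysis of a tertiary carbinol made from a methyl ketone and the chain Grignard reagent); then read the γ-lactone as the Baeyer–Villiger product of a cyclobutanone and cut C1–C2 and C3–C4 together as an intramolecular ketene–enol ether [2+2] cycloaddition.
2. Enabling feature: C1–C2–C3–C4 of the lactone ring, with oxygen on C3 and a quaternary, oxygen-bearing C4, is the retron of a 3-alkoxy-2,2-dialkylcyclobutanone; C5 plus an oxygen on C6 is a three-atom tether, so a temporary oxolane (O, C3, C4, C5, C6) closes together with the four-membered ring.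
3. Forward order: cyclobutanone and temporary oxolane (step 3), ring expansion to the γ-lactone (step 4), oxolane opened to butenolide and C6 ketone (steps 5, 6), chain joined at C6 (step 8), hydroperoxide (step 9), 1,2-dioxane (step 10), phenol freed (step 11).
4. Stereochemistry: the C6–H carbinol of (S)-γ-valerolactone directs C4 in the cycloaddition and is then erased; C3 follows from C4 in the cis-selective oxa-Michael closure; C6 is created without control and its epimer is separated.

Key step: step 3

Remark: C6 carries a methyl and an n-alkyl group that no existing stereocentre can tell apart, so both C6 epimers are formed in step 9 and the unwanted one is removed after ring closure in step 10.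

**Route**

Step 1
Reactants: 1 (S)-γ-valerolactone
Product: 3 (5S)-3,5-dimethyloxolan-2-one (both C3 epimers), via lithium enolate 2 (not isolated)
Conditions: LiN(iPr)2, THF, −78 °C; MeI, −78 → −20 °C
Reagents that add atoms: iodomethane CI
Why: Lithium enolate alkylation of a γ-lactone; the new α-centre is of no consequence because it becomes the ketene carbon in step 3, and the (5S) carbinol centre is not touched.

Step 2
Reactants: 3 (5S)-3,5-dimethyloxolan-2-one
Product: 5 potassium (4S)-4-(ethenyloxy)-2-methylpentanoate, via potassium hydroxy carboxylate 4 (not isolated)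
Conditions: KOH (1.0 equiv), MeOH–H2O, rt, evaporation; then HC≡CH (1 atm), KOH (cat.), DMSO, 80 °C
Reagents that add atoms: potassium hydroxide [K+].[OH-]; acetylene C#C
Why: Saponification gives a carboxylate that cannot relactonise, and base-catalysed nucleophilic vinylation of the secondary alcohol with acetylene should install the enol ether without exposing it to acid; the (4S) centre is not involved.

Step 3
Reactants: 5 potassium (4S)-4-(ethenyloxy)-2-methylpentanoate
Product: 8 (1S,3S,5S)-3,5-dimethyl-2-oxabicyclo[3.2.0]heptan-6-one, via acyloxypyridinium salt 6 (not isolated), via ketene 7 (not isolated)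
Conditions: 2-chloro-1-methylpyridinium iodide, 18-crown-6 (cat.), MeCN, rt; then slow addition to Et3N, MeCN, reflux (high dilution)
Reagents that add atoms: none
Why: Activation of the carboxylate as its 2-acyloxypyridinium salt and base-induced loss of 1-methylpyridin-2-one should give methyl(alkyl)ketene 7, which the tethered enol ether traps in a thermal [2+2] cycloaddition (antarafacial ketene component, concerted but asynchronous); the closest known reaction type is the intramolecular ketene–alkene cycloaddition of unsaturated acids with a three-atom tether. The electrophilic ketene carbonyl carbon (C1) bonds to the nucleophilic terminal CH2 of the enol ether (C2) and the ketene α-carbon (C4) to the oxygen-bearing carbon (C3), so polarity and tether length both call for the fused adduct; the oxolane (O, C3, C4, C5, C6) closes in the 5-exo sense at the enol ether and the four-membered ring closes with the second bond C1–C2. C3 and C4 must be cis because of the bicyclo[3.2.0] fusion, and their absolute sense is set by the (S)-carbinol carbon C6, whose methyl group should take the convex, pseudo-equatorial position of the forming oxolane, cis to the C4 methyl group and away from the cyclobutanone. The step needs facial selectivity relative to C6 and suppression of ketene dimerisation; the first rests on this envelope preference (a minor isomer with the C6 methyl on the concave face would be removed by chromatography), the second on slow addition at high dilution.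

Step 4
Reactants: 8 (1S,3S,5S)-3,5-dimethyl-2-oxabicyclo[3.2.0]heptan-6-one
Product: 9 (3aS,5S,6aS)-5,6a-dimethyltetrahydrofuro[3,2-b]furan-2(3H)-one
Conditions: mCPBA, CH2Cl2, 0 °C → rt
Reagents that add atoms: 3-chloroperbenzoic acid OOC(=O)c1cccc(Cl)c1
Why: Baeyer–Villiger oxidation of a strained cyclobutanone; the quaternary C4 migrates in preference to the CH2 group and with retention, which turns the cyclobutanone into the γ-lactone with the (S)-configured C4–O bond of the target.

Step 5
Reactants: 9 (3aS,5S,6aS)-5,6a-dimethyltetrahydrofuro[3,2-b]furan-2(3H)-one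
Product: 12 (5S)-5-methyl-5-[(2S)-2-(trimethylsilyloxy)propyl]furan-2(5H)-one, via lithium enolate 10 (not isolated), via lithium alkoxide 11 (not isolated)
Conditions: LiN(SiMe3)2, THF, −78 → −40 °C; Me3SiCl, −78 °C
Reagents that add atoms: chlorotrimethylsilane C[Si](C)(C)Cl
Why: E1cB β-elimination (retro-oxa-Michael) of the lactone enolate, driven by the change from an ester enolate to a far less basic alkoxide, should open the temporary oxolane to the butenolide, and cold silylation should prevent re-addition; C4 is quaternary and unaffected, C3 becomes sp2.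

Step 6
Reactants: 12 (5S)-5-methyl-5-[(2S)-2-(trimethylsilyloxy)propyl]furan-2(5H)-one
Product: 14 (5S)-5-methyl-5-(2-oxopropyl)furan-2(5H)-one, via alcohol 13 (not isolated)
Conditions: CrO3, H2SO4, H2O, acetone, 0 °C
Reagents that add atoms: none
Why: Jones oxidation, in which the acidic medium cleaves the trimethylsilyl ether and chromic acid oxidises the secondary alcohol to the methyl ketone without touching the butenolide; the relay stereocentre at C6 is erased here as planned.

Step 7
Reactants: 15 (4-bromophenoxy)tri(propan-2-yl)silane; 16 1,9-dibromononane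
Product: 18 [4-(9-bromononyl)phenoxy]tri(propan-2-yl)silane, via aryl Grignard reagent 17 (not isolated)
Conditions: Mg, THF; then 16 (3 equiv), Li2CuCl4 (3 mol %), THF, 0 °C
Reagents that add atoms: none
Why: Copper-catalysed coupling of an aryl Grignard reagent with a primary alkyl bromide; the excess of dibromide should suppress double coupling, and no stereocentre is involved.

Step 8
Reactants: 18 [4-(9-bromononyl)phenoxy]tri(propan-2-yl)silane; 14 (5S)-5-methyl-5-(2-oxopropyl)furan-2(5H)-one
Product: 20 (5S)-5-[2-hydroxy-2-methyl-11-(4-{[tri(propan-2-yl)silyl]oxy}phenyl)undecyl]-5-methylfuran-2(5H)-one (both C6 epimers), via alkyl Grignard reagent 19 (not isolated)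
Conditions: Mg, THF; CeCl3, THF, −78 °C; then 14; AcOH, −78 °C
Reagents that add atoms: none
Why: CeCl3-mediated Grignard addition to a ketone: the weakly basic organocerium species should add to the methyl ketone faster than it enolises it (which would expel the lactone carboxylate by β-elimination) or attacks the butenolide, and the cold acidic quench keeps the tertiary alkoxide from adding to C3; the carbinol centre C6 forms as both epimers, which does not matter because it is ionised in step 9.

Step 9
Reactants: 20 tertiary alcohol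
Product: 21 (5S)-5-[2-hydroperoxy-2-methyl-11-(4-{[tri(propan-2-yl)silyl]oxy}phenyl)undecyl]-5-methylfuran-2(5H)-one (both C6 epimers)
Conditions: H2O2 (50 % aq.), H2SO4 (cat.), Et2O, 0 °C
Reagents that add atoms: hydrogen peroxide OO
Why: Acid-catalysed perhydrolysis of a tertiary alcohol (SN1 capture of the tertiary C6 cation by H2O2), which the electron-poor butenolide and the vinylogously deactivated C4–O bond should survive; C6 is formed without control as both epimers.

Step 10
Reactants: 21 hydroperoxide
Product: 22 O-triisopropylsilyl plakortolide F (3S,4S,6R)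
Conditions: Et2NH, CF3CH2OH, rt; chromatography
Reagents that add atoms: none
Why: Intramolecular oxa-Michael addition of the hydroperoxide to the butenolide (6-exo-trig) closes the 1,2-dioxane; the tether from C4 can deliver the peroxide oxygen only to the face of C3 that gives the cis-fused bicycle, which sets C3 as (S), and the (6R) product is separated from its C6 epimer at this stage.

Step 11
Reactants: 22 O-triisopropylsilyl plakortolide F
Product: 23 plakortolide F
Conditions: Bu4NF, AcOH, THF, 0 °C
Reagents that add atoms: none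
Why: Fluoride cleavage of the aryl silyl ether, buffered with acetic acid so that neither the peroxide nor the lactone meets free phenoxide or hydroxide; no stereocentre is touched.

**Compound list**

1 | (S)-γ-valerolactone, (5S)-5-methyloxolan-2-one | C[C@H]1CCC(=O)O1 | starting material
2 | lithium (5S)-5-methyl-4,5-dihydrofuran-2-olate | [Li+].[O-]C1=CC[C@H](C)O1 | intermediate
3 | (5S)-3,5-dimethyloxolan-2-one (both C3 epimers) | C[C@H]1CC(C)C(=O)O1 | intermediate
4 | potassium (4S)-4-hydroxy-2-methylpentanoate | C[C@H](O)CC(C)C(=O)[O-].[K+] | intermediate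
5 | potassium (4S)-4-(ethenyloxy)-2-methylpentanoate | C[C@H](OC=C)CC(C)C(=O)[O-].[K+] | intermediate
6 | 2-{[(4S)-4-(ethenyloxy)-2-methylpentanoyl]oxy}-1-methylpyridinium iodide | C[C@H](OC=C)CC(C)C(=O)Oc1cccc[n+]1C.[I-] | intermediate
7 | (4S)-4-(ethenyloxy)-2-methylpent-1-en-1-one (ketene) | C[C@H](OC=C)CC(C)=C=O | intermediate
8 | (1S,3S,5S)-3,5-dimethyl-2-oxabicyclo[3.2.0]heptan-6-one | O=C1C[C@@H]2O[C@@H](C)C[C@]12C | intermediate
9 | (3aS,5S,6aS)-5,6a-dimethyltetrahydrofuro[3,2-b]furan-2(3H)-one | O=C1C[C@@H]2O[C@@H](C)C[C@]2(C)O1 | intermediate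
10 | lithium enolate of 9 | [Li+].[O-]C1=C[C@@H]2O[C@@H](C)C[C@]2(C)O1 | intermediate
11 | lithium (2S)-1-[(2S)-2-methyl-5-oxo-2,5-dihydrofuran-2-yl]propan-2-olate | C[C@H]([O-])C[C@]1(C)OC(=O)C=C1.[Li+] | intermediate
12 | (5S)-5-methyl-5-[(2S)-2-(trimethylsilyloxy)propyl]furan-2(5H)-one | C[C@H](O[Si](C)(C)C)C[C@]1(C)OC(=O)C=C1 | intermediate
13 | (5S)-5-[(2S)-2-hydroxypropyl]-5-methylfuran-2(5H)-one | C[C@H](O)C[C@]1(C)OC(=O)C=C1 | intermediate
14 | (5S)-5-methyl-5-(2-oxopropyl)furan-2(5H)-one | CC(=O)C[C@]1(C)OC(=O)C=C1 | intermediate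
15 | (4-bromophenoxy)tri(propan-2-yl)silane | CC(C)[Si](Oc1ccc(Br)cc1)(C(C)C)C(C)C | starting material
16 | 1,9-dibromononane | BrCCCCCCCCCBr | starting material
17 | (4-{[tri(propan-2-yl)silyl]oxy}phenyl)magnesium bromide | CC(C)[Si](Oc1ccc([Mg]Br)cc1)(C(C)C)C(C)C | intermediate
18 | [4-(9-bromononyl)phenoxy]tri(propan-2-yl)silane | CC(C)[Si](Oc1ccc(CCCCCCCCCBr)cc1)(C(C)C)C(C)C | intermediate
19 | [9-(4-{[tri(propan-2-yl)silyl]oxy}phenyl)nonyl]magnesium bromide | CC(C)[Si](Oc1ccc(CCCCCCCCC[Mg]Br)cc1)(C(C)C)C(C)C | intermediate
20 | (5S)-5-[2-hydroxy-2-methyl-11-(4-{[tri(propan-2-yl)silyl]oxy}phenyl)undecyl]-5-methylfuran-2(5H)-one (both C6 epimers) | CC(O)(CCCCCCCCCc1ccc(O[Si](C(C)C)(C(C)C)C(C)C)cc1)C[C@]1(C)OC(=O)C=C1 | intermediate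
21 | (5S)-5-[2-hydroperoxy-2-methyl-11-(4-{[tri(propan-2-yl)silyl]oxy}phenyl)undecyl]-5-methylfuran-2(5H)-one (both C6 epimers) | CC(OO)(CCCCCCCCCc1ccc(O[Si](C(C)C)(C(C)C)C(C)C)cc1)C[C@]1(C)OC(=O)C=C1 | intermediate
22 | O-triisopropylsilyl plakortolide F (3S,4S,6R) | C[C@@]1(CCCCCCCCCc2ccc(O[Si](C(C)C)(C(C)C)C(C)C)cc2)C[C@]2(C)OC(=O)C[C@@H]2OO1 | intermediate
23 | plakortolide F | C[C@@]1(CCCCCCCCCc2ccc(O)cc2)C[C@]2(C)OC(=O)C[C@@H]2OO1 | target

**Step count and risks**

Total: 11 steps. Longest linear sequence: 10 steps (1–6, then 8–11); step 7 prepares the chain fragment.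

Steps most likely to fail:

Step 3. The ketene may dimerise faster than it cyclises, or the C6 methyl group may discriminate the two faces too weakly, which would lower the enantiomeric purity at C4 once C6 is erased. The fallback sets out from 3 and replaces the cycloaddition by enolate oxygenation, which also bypasses steps 2 and 4. The lithium enolate of 3 is hydroxylated with 2-(phenylsulfonyl)-3-phenyloxaziridine, anti to the C6 methyl group as is usual for γ-substituted lactone enolates, to give (3S,5S)-3-hydroxy-3,5-dimethyloxolan-2-one F1. Reduction with iBu2AlH gives the lactol (3S,5S)-3,5-dimethyloxolane-2,3-diol F2, and Wittig reaction with Ph3P=CHCO2Et gives ethyl (2E,4S,6S)-4,6-dihydroxy-4-methylhept-2-enoate F3. A catalytic base (DBU) should then bring about oxa-Michael addition of the C6 hydroxyl and lactonisation of the C4 hydroxyl, and the route is rejoined at 9.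

Step 5. The oxolane may re-close by oxa-Michael addition during the quench, or the enolate may be silylated before it eliminates. The fallback sets out from 9 and opens the ether by oxidation instead of elimination. RuCl3 (cat.) with NaIO4 should oxidise the ether methine at C6, which is more electron-rich than the C3–H next to the lactone, and the resulting hemiketal opens to (4S,5S)-4-hydroxy-5-methyl-5-(2-oxopropyl)oxolan-2-one F4. Mesylation (MsCl, Et3N) gives the mesylate of F4, (2S,3S)-2-methyl-5-oxo-2-(2-oxopropyl)oxolan-3-yl methanesulfonate F5, which eliminates in the same flask, and the route is rejoined at 14.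

Step 9. The C6 cation may lose a proton or be captured internally instead of by H2O2, or the hydroperoxide may undergo acid-induced O–O cleavage with migration. The fallback sets out from 20 and installs the peroxide by a radical process. Burgess dehydration should give a mixture of the alkenes (5S)-5-methyl-5-[2-methylidene-11-(4-{[tri(propan-2-yl)silyl]oxy}phenyl)undecyl]furan-2(5H)-one F6, the C6=C7 isomer (5S)-5-methyl-5-[2-methyl-11-(4-{[tri(propan-2-yl)silyl]oxy}phenyl)undec-2-enyl]furan-2(5H)-one F7 and the C5=C6 isomer (5R)-5-methyl-5-[2-methyl-11-(4-{[tri(propan-2-yl)silyl]oxy}phenyl)undec-1-enyl]furan-2(5H)-one F8. All three should converge in a Mukaiyama–Isayama hydroperoxysilylation (Co(acac)2 cat., O2, Et3SiH) on the tertiary C6 radical to give the triethylsilyl peroxide (5S)-5-methyl-5-[2-methyl-2-(triethylsilylperoxy)-11-(4-{[tri(propan-2-yl)silyl]oxy}phenyl)undecyl]furan-2(5H)-one F9. Mild acid (AcOH, H2O, THF) frees the hydroperoxide, and the route is rejoined at 21.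

**Further compounds**

F1 | step 3 | (3S,5S)-3-hydroxy-3,5-dimethyloxolan-2-one | C[C@H]1C[C@](C)(O)C(=O)O1
F2 | step 3 | (3S,5S)-3,5-dimethyloxolane-2,3-diol (both anomers) | C[C@H]1C[C@](C)(O)C(O)O1
F3 | step 3 | ethyl (2E,4S,6S)-4,6-dihydroxy-4-methylhept-2-enoate | C[C@H](O)C[C@](C)(O)/C=C/C(=O)OCC
F4 | step 5 | (4S,5S)-4-hydroxy-5-methyl-5-(2-oxopropyl)oxolan-2-one | CC(=O)C[C@]1(C)OC(=O)C[C@@H]1O
F5 | step 5 | (2S,3S)-2-methyl-5-oxo-2-(2-oxopropyl)oxolan-3-yl methanesulfonate | CC(=O)C[C@]1(C)OC(=O)C[C@@H]1OS(C)(=O)=O
F6 | step 9 | (5S)-5-methyl-5-[2-methylidene-11-(4-{[tri(propan-2-yl)silyl]oxy}phenyl)undecyl]furan-2(5H)-one | C=C(CCCCCCCCCc1ccc(O[Si](C(C)C)(C(C)C)C(C)C)cc1)C[C@]1(C)OC(=O)C=C1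
F7 | step 9 | (5S)-5-methyl-5-[2-methyl-11-(4-{[tri(propan-2-yl)silyl]oxy}phenyl)undec-2-enyl]furan-2(5H)-one (E and Z) | CC(=CCCCCCCCCc1ccc(O[Si](C(C)C)(C(C)C)C(C)C)cc1)C[C@]1(C)OC(=O)C=C1
F8 | step 9 | (5R)-5-methyl-5-[2-methyl-11-(4-{[tri(propan-2-yl)silyl]oxy}phenyl)undec-1-enyl]furan-2(5H)-one (E and Z) | CC(CCCCCCCCCc1ccc(O[Si](C(C)C)(C(C)C)C(C)C)cc1)=C[C@]1(C)OC(=O)C=C1
F9 | step 9 | (5S)-5-methyl-5-[2-methyl-2-(triethylsilylperoxy)-11-(4-{[tri(propan-2-yl)silyl]oxy}phenyl)undecyl]furan-2(5H)-one (both C6 epimers) | CC(OO[Si](CC)(CC)CC)(CCCCCCCCCc1ccc(O[Si](C(C)C)(C(C)C)C(C)C)cc1)C[C@]1(C)OC(=O)C=C1
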